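**Retrosynthetic overview**
1. The C2–aryl bond is cut last: the (2S) centre comes from an enantioselective rhodium-catalysed 1,4-addition of the ring B boronic acid to 5,7-dimethoxy-8-prenylchromone.
2. The chromone is cut through both rings at once: a Diels–Alder benzannulation of a 2-prenyl vinylketene acetal (C8a–C8–C7–C6) with a methoxy ynone (C4a≡C5) builds ring A, and the one phenol this unmasks closes the pyranone ring (O1–C2) in the same operation.
3. The diene comes from methyl acetoacetate and prenyl bromide; the ynone comes from methyl 3-methoxyacrylate and the alkynyl ether anion of chloroacetaldehyde dimethyl acetal.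
4. Ring order: ring B is bought, rings A and C form together (step 6), the stereocentre is set last (step 7).

Assumption: the SMILES is read as the (2S)-flavanone; routine reagents and the chiral ligand are bought.

**Step 1**
Reactants: 1 methyl acetoacetate (methyl 3-oxobutanoate); 2 prenyl bromide (1-bromo-3-methylbut-2-ene)
Product: 3 methyl 2-acetyl-5-methylhex-4-enoate (racemic)
Conditions: K2CO3, acetone, reflux
Reagents that add atoms: none
Why: Acetoacetic ester alkylation: the potassium enolate is C-alkylated by the primary allylic bromide (SN2), and the new stereocentre is racemic and is lost again in step 2.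

**Step 2**
Reactants: 3 methyl 2-acetyl-5-methylhex-4-enoate
Product: 4 methyl 3-methoxy-2-(3-methylbut-2-en-1-yl)but-2-enoate (E/Z mixture)
Conditions: NaH, DMPU/THF, 0 °C; Me2SO4, 0→23 °C
Reagents that add atoms: dimethyl sulfate, COS(=O)(=O)OC
Why: Enolate O-alkylation: the sodium enolate of the α-substituted β-keto ester, poorly ion-paired in DMPU, is methylated by the hard electrophile at oxygen (C-methylation would create a hindered quaternary carbon), and the E/Z mixture does not matter because both isomers give the same dienolate.

**Step 3**
Reactants: 4 methyl 3-methoxy-2-(3-methylbut-2-en-1-yl)but-2-enoate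
Product: 5 {[1,3-dimethoxy-2-(3-methylbut-2-en-1-yl)buta-1,3-dien-1-yl]oxy}trimethylsilane (2-prenyl Brassard-type diene, ketene acetal geometry mixed)
Conditions: LiN(i-Pr)2, THF, −78 °C; Me3SiCl, −78→0 °C; filter, distil
Reagents that add atoms: chlorotrimethylsilane, C[Si](C)(C)Cl
Why: Silyl ketene acetal formation as in the preparation of Brassard's diene: kinetic γ-deprotonation at the unhindered methyl group gives the through-conjugated dienolate, which Me3SiCl traps on oxygen.

**Step 4**
Reactants: 6 methyl (E)-3-methoxyprop-2-enoate (methyl 3-methoxyacrylate)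
Product: 7 (E)-N,3-dimethoxy-N-methylprop-2-enamide
Conditions: MeNHOMe·HCl, i-PrMgCl, THF, −20 °C
Reagents that add atoms: N,O-dimethylhydroxylamine hydrochloride, CNOC.Cl
Why: Weinreb amide synthesis by aminolysis of the ester with the chloromagnesium amide formed in the flask, which attacks the carbonyl group and leaves the E-enol ether untouched.

**Step 5**
Reactants: 8 2-chloro-1,1-dimethoxyethane (chloroacetaldehyde dimethyl acetal); 7 (E)-N,3-dimethoxy-N-methylprop-2-enamide
Product: 10 (E)-1,5-dimethoxypent-1-en-4-yn-3-one, via lithium methoxyacetylide 9 (not isolated)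
Conditions: LiNEt2 (3.1 equiv, from Et2NH and n-BuLi), THF, 0 °C; then 7, −78→−20 °C; inverse quench into cold aq. citric acid
Reagents that add atoms: none
Why: Two base-induced eliminations (methanol and HCl) and a deprotonation turn the chloroacetal into the alkynyl ether anion, which adds once to the Weinreb amide (Weinreb ketone synthesis, chelated tetrahedral intermediate), and the cold acidic inverse quench protonates the amines before they can add to the push–pull ynone.

**Step 6 (key step)**
Reactants: 5 {[1,3-dimethoxy-2-(3-methylbut-2-en-1-yl)buta-1,3-dien-1-yl]oxy}trimethylsilane; 10 (E)-1,5-dimethoxypent-1-en-4-yn-3-one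
Product: 14 5,7-dimethoxy-8-(3-methylbut-2-en-1-yl)-4H-chromen-4-one, via cyclohexadiene cycloadduct 11 (not isolated), via aryl silyl ether 12 (not isolated), via hydroxyaryl methoxyvinyl ketone 13 (not isolated)
Conditions: toluene, 100 °C; then 1 M HCl, THF, 23 °C
Reagents that add atoms: none
Why: Proposed new method: the diene should add across the ketone-conjugated π bond of the push–pull ynone as in the known Brassard benzannulation of alkynoates and alkynones (closest case: Brassard's diene with methyl but-2-ynoate giving methyl everninate), its nucleophilic CH2 terminus bonding to the methoxy-bearing alkyne carbon and its ketene acetal carbon to the acyl-bearing one; the cyclohexadiene ketal then loses methanol to give ring A, whose only free hydroxyl (next to the prenyl group, ortho to the ketone) is unmasked by acid and closes onto the β-methoxyvinyl ketone by addition–elimination (classical chromone cyclocondensation), so both rings and the 5,7-dimethoxy-8-prenyl pattern arise in one operation without regiochemical ambiguity and no stereocentre is formed.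

**Step 7**
Reactants: 14 5,7-dimethoxy-8-(3-methylbut-2-en-1-yl)-4H-chromen-4-one; 15 (3-hydroxy-4-methoxyphenyl)boronic acid
Product: 16 (2S)-2-(3-hydroxy-4-methoxyphenyl)-5,7-dimethoxy-8-(3-methylbut-2-en-1-yl)-2,3-dihydro-4H-chromen-4-one (target)
Conditions: [Rh(OH)(cod)]2 (3 mol %), (S)-MeO-F12-BIPHEP [(S)-2,2'-bis{bis(3,4,5-trifluorophenyl)phosphino}-6,6'-dimethoxy-1,1'-biphenyl] (7 mol %), 15 (3 equiv), toluene/H2O, 40 °C, no added base
Reagents that add atoms: none
Why: Hayashi–Miyaura rhodium-catalysed asymmetric 1,4-addition of an arylboronic acid to a chromone: the aryl–rhodium complex inserts the C2=C3 bond from one face and water protonates the rhodium enolate, the (S)-ligand being expected by the Hayashi–Miyaura model for cyclic enones to give 2S (the sense is confirmed by chiral HPLC and the (R)-ligand gives the antipode), while the base-free medium prevents racemisation by ring opening to the chalcone.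

**Compound list**
1 | methyl acetoacetate (methyl 3-oxobutanoate) | COC(=O)CC(C)=O | starting material
2 | prenyl bromide (1-bromo-3-methylbut-2-ene) | CC(C)=CCBr | starting material
3 | methyl 2-acetyl-5-methylhex-4-enoate (racemic) | COC(=O)C(CC=C(C)C)C(C)=O | intermediate
4 | methyl 3-methoxy-2-(3-methylbut-2-en-1-yl)but-2-enoate (E/Z mixture) | COC(=O)C(CC=C(C)C)=C(C)OC | intermediate
5 | {[1,3-dimethoxy-2-(3-methylbut-2-en-1-yl)buta-1,3-dien-1-yl]oxy}trimethylsilane (ketene acetal geometry mixed) | COC(O[Si](C)(C)C)=C(CC=C(C)C)C(OC)=C | intermediate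
6 | methyl (E)-3-methoxyprop-2-enoate | CO/C=C/C(=O)OC | starting material
7 | (E)-N,3-dimethoxy-N-methylprop-2-enamide | CO/C=C/C(=O)N(C)OC | intermediate
8 | 2-chloro-1,1-dimethoxyethane | COC(CCl)OC | starting material
9 | lithium methoxyacetylide (1-lithio-2-methoxyethyne) | [Li]C#COC | intermediate
10 | (E)-1,5-dimethoxypent-1-en-4-yn-3-one | CO/C=C/C(=O)C#COC | intermediate
11 | (E)-3-methoxy-1-[2,4,6-trimethoxy-5-(3-methylbut-2-en-1-yl)-6-(trimethylsilyloxy)cyclohexa-1,4-dien-1-yl]prop-2-en-1-one (racemic at C6) | CO/C=C/C(=O)C1=C(OC)CC(OC)=C(CC=C(C)C)C1(OC)O[Si](C)(C)C | intermediate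
12 | (E)-1-[4,6-dimethoxy-3-(3-methylbut-2-en-1-yl)-2-(trimethylsilyloxy)phenyl]-3-methoxyprop-2-en-1-one | CO/C=C/C(=O)c1c(OC)cc(OC)c(CC=C(C)C)c1O[Si](C)(C)C | intermediate
13 | (E)-1-[2-hydroxy-4,6-dimethoxy-3-(3-methylbut-2-en-1-yl)phenyl]-3-methoxyprop-2-en-1-one | CO/C=C/C(=O)c1c(OC)cc(OC)c(CC=C(C)C)c1O | intermediate
14 | 5,7-dimethoxy-8-(3-methylbut-2-en-1-yl)-4H-chromen-4-one | COc1cc(OC)c2c(c1CC=C(C)C)occc2=O | intermediate
15 | (3-hydroxy-4-methoxyphenyl)boronic acid | COc1ccc(B(O)O)cc1O | starting material
16 | (2S)-2-(3-hydroxy-4-methoxyphenyl)-5,7-dimethoxy-8-(3-methylbut-2-en-1-yl)-2,3-dihydro-4H-chromen-4-one | COc1ccc([C@@H]2CC(=O)c3c(OC)cc(OC)c(CC=C(C)C)c3O2)cc1O | target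

**Step count and risks**
Total steps: 7. Longest linear sequence: 5 steps (1, 2, 3, 6, 7); steps 4 and 5 form the second branch, which joins at step 6.

Steps most likely to fail:

Step 6. The push–pull ynone 10 may be too electron-rich a dienophile, so that diene 5 decomposes before it cycloadds. The fallback sets out from 4 (with 10) and comes back at 14, building the same two rings by an anionic instead of a pericyclic path. LiN(i-Pr)2 deprotonates 4 at the γ-methyl group in THF at −78 °C and the dienolate adds in conjugate fashion to the methoxy-bearing alkyne carbon of 10. An acetic acid quench at −78 °C protonates the allenolate before it can expel methoxide and gives methyl 3,5,9-trimethoxy-2-(3-methylbut-2-en-1-yl)-7-oxonona-2,5,8-trienoate F1. KOt-Bu in THF at 0 °C then removes a C4 proton, the vinylogous enolate closes C6 onto the ester (Dieckmann-type condensation, then tautomerisation to the phenolate of 13), and the phenolate cyclises onto the methoxyvinyl ketone to give 14 in the same flask.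

Step 7. The electron-rich, peri-methoxylated chromone 14 may react slowly or with low selectivity, and the free phenol of 15 may favour protodeboronation. The fallback sets out from 14 (with 15) and comes back at 16, setting C2 by hydride delivery instead of aryl delivery. Pd(OCOCF3)2 in DMSO/AcOH under O2 effects conjugate arylation followed by aerobic dehydrogenation to the flavone 2-(3-hydroxy-4-methoxyphenyl)-5,7-dimethoxy-8-(3-methylbut-2-en-1-yl)-4H-chromen-4-one F2. Copper hydride generated from Cu(OAc)2, one enantiomer of DTBM-SEGPHOS and (EtO)2MeSiH with t-BuOH in toluene then reduces the C2=C3 bond by enantioselective 1,4-addition; the ligand enantiomer that gives 2S is fixed by assay.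

Step 5. The vinylogous Weinreb amide 7 is a deactivated acylating agent, and the ynone 10 can be lost to conjugate addition of the amines on work-up. The fallback sets out from 7 and comes back at 10 through the alcohol oxidation level. i-Bu2AlH in THF at −78 °C reduces 7 to (E)-3-methoxyprop-2-enal F3. The acetylide 9, made as in step 5, adds to the aldehyde to give (E)-1,5-dimethoxypent-1-en-4-yn-3-ol F4, which has no conjugate acceptor for the amines to attack. MnO2 in CH2Cl2 then oxidises this allylic, propargylic alcohol to 10 under neutral conditions.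

**Further compounds**
F1 | step 6 | methyl 3,5,9-trimethoxy-2-(3-methylbut-2-en-1-yl)-7-oxonona-2,5,8-trienoate (8E; geometry at C2 and C5 mixed) | COC(=O)C(CC=C(C)C)=C(OC)CC(OC)=CC(=O)/C=C/OC
F2 | step 7 | 2-(3-hydroxy-4-methoxyphenyl)-5,7-dimethoxy-8-(3-methylbut-2-en-1-yl)-4H-chromen-4-one | COc1ccc(-c2cc(=O)c3c(OC)cc(OC)c(CC=C(C)C)c3o2)cc1O
F3 | step 5 | (E)-3-methoxyprop-2-enal | CO/C=C/C=O
F4 | step 5 | (E)-1,5-dimethoxypent-1-en-4-yn-3-ol (racemic) | CO/C=C/C(O)C#COC
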